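Reagent charged over 3 times the starting material charged is the ratio I would ask about first in any of these flasks.

| flask | starting material | reagent | capture agent | remark | time |
|---|---|---|---|---|---|
| spring | 0.80 M | 0.46 M | 0.24 M | run made earlier |  |
| dusk | 0.80 M | 1.1 M | 0.24 M | run made earlier |  |
| summer | 0.80 M | 2.3 M | 0.24 M | run made earlier |  |
| midnight | 1.4 M | 0.88 M | 0.24 M | run made earlier |  |
| violet | 0.80 M | 0.880 M | 0.240 M |  | 5.0 h |
| green | 2.5 M | 0.400 M | 0.500 M |  | 5.0 h |
| grey | 0.50 M | 2.50 M | 0.240 M |  | 5.0 h |
| ochre | 0.80 M | 0.400 M | 0.0800 M |  | 5.0 h |

| run | time / h | bis adduct / % | triple product / % |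
|---|---|---|---|
| spring | 0.667 | 5 | 4 |
| spring | 1.33 | 2 | 3 |
| spring | 2.00 | 0 | 3 |
| spring | 3.00 | 4 | 0 |
| spring | 4.00 | 3 | 6 |
| dusk | 0.333 | 2 | 0 |
| dusk | 0.833 | 6 | 6 |
| dusk | 1.50 | 5 | 8 |
| dusk | 2.50 | 5 | 19 |
| dusk | 4.00 | 5 | 21 |
| summer | 0.333 | 10 | 8 |
| summer | 0.833 | 6 | 25 |
| summer | 1.50 | 3 | 45 |
| summer | 2.50 | 4 | 53 |
| summer | 4.00 | 0 | 68 |
| midnight | 0.250 | 0 | 0 |
| midnight | 0.500 | 1 | 3 |
| midnight | 1.00 | 7 | 2 |
| midnight | 2.00 | 2 | 1 |
| midnight | 4.00 | 4 | 8 |

(standard deviation of a reading: 2 percentage points)

- no earlier run changes the charge of capture agent; that part of a forecast is a guess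

- the flasks put in order of share of bis adduct in all that became bis adduct or triple product or trapped intermediate, best first, at 5.0 h (violet / green / grey / ochre)
- the same order at 1.0 h (violet / green / grey / ochre)
- the share of bis adduct in all that became bis adduct or triple product or trapped intermediate of the flask you put first, at 5.0 h
- the share of bis adduct in all that became bis adduct or triple product or trapped intermediate of the flask you put last, at 5.0 h

*Why that ratio?* If the names mean what they say, a triple product has taken 3 reagent. So coverage, c(reagent)/(3 c(starting material)), is the largest fraction of the starting material that the charge can carry to triple product. For grey it is 1.67.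

*Do the runs obey it?* Summer and dusk do, as readings with a scatter of 2 percentage points. At 4.00 h the summer run reads 68% triple product against a ceiling of 95.8%, and the dusk run reads 21% against 45.8%.

*And the new flasks?* Violet has 0.367, ochre 0.167 and green 0.0533. Grey stands above them and is the one flask above 1.

*But a ceiling is not a rate. What does it buy you?* It buys a floor. Even if every starting material in grey became triple product, 40.0% of the reagent would remain, which is 1.00 M. The summer run, charged with 2.3 M, reads 0% bis adduct at 4.00 h, a reading with a scatter of 2 points. So I put grey last at 5.0 h and commit to at least that floor of reagent left.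

*Does coverage rank the other three?* No. Green has the lowest coverage but also 0.500 M of capture agent, and no run varies that charge, so I leave those three unranked.

The forecast gives ochre > violet > green > grey at 5.0 h, ochre > violet > grey > green at 1.0 h, top 40% and low 1%, with the words “Grey has excess reagent, so bis adduct goes to triple product”.

The simulation gives ochre > violet > green > grey at 5.0 h and ochre > violet > green > grey at 1.0 h, with top 29.5% and low 0.313%.

    mono adduct + capture agent → trapped intermediate (k = 1.10 × 10⁻⁴ /M/s)
    reagent + bis adduct → triple product (k = 0.00140 /M/s)
    reagent + mono adduct → bis adduct (k = 1.50 × 10⁻⁴ /M/s)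
    starting material + reagent → mono adduct (k = 4.80 × 10⁻⁴ /M/s)

In grey at 5.00 h, bis adduct is made at 0.879 of the rate at which it is used, each step taken net, and it stands at 0.305% beside 88.3% triple product. Reagent stands at 44.6% of its charge, above the reckoned floor of 40.0%.

The neighbour of grey charged with 1.2 M of starting material has coverage 0.694, so its triple product can reach at most 69.4% of the starting material charged. Computed, it holds 50.6% triple product and 2.53% of its reagent, with a bis adduct share of 5.82%.

The runs were computed for substances that don't exist; the scatter is artificial.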